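**Retrosynthetic overview**
1. The 1,2-dioxane is made last: C13–OO by perhydrolysis of a (13S,14S)-epoxide with inversion, then O–C16 and the C17 centre by peroxy-Michael addition inside a temporary C14–O–C18 lactone; the temporary C14 oxygen is finally removed by radical deoxygenation.
2. The side chain C13–C18 is grown from a C13 aldehyde: alkyne, Zr-catalysed methylalumination/ethylene oxide, Z-selective olefination.
3. Ring B is annulated onto ring A in one operation from allylic alcohol 11 and enol ether 14: enol-ether exchange (temporary O5–C12 bond), Claisen shift (C9–C10), carbonyl-ene closure (C5–C6); C8 of 11 is a relay stereocentre.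
4. Enabling feature: the C5 carbinol carbon and the quaternary C10 are the adjacent fusion atoms of rings A and B, i.e. the carbonyl and α-carbon of 2,2,6-trimethylcyclohexanone, so its enol oxygen O5 can deliver C9 to C10 by a [3,3] shift and the regenerated C5=O can accept C6.
5. Ring order: ring A (bought), ring B (step 10), dioxane (step 20); chirality comes from methyl (S)-3-hydroxy-2-methylpropanoate (C8), (R)-glyceraldehyde acetonide (C12, relayed to C9, C10, C5) and an L-fructose-derived ketone (C13, relayed to C16, C17).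

Key step: step 10

Remark: atoms are numbered C1–C10 in the decalin (C5 = carbinol carbon, C10 = angular methyl carbon, C8 = methyl-bearing CH, C9 = side-chain-bearing CH), C11–C12 in the ethylene bridge, C13–C16 in the dioxane (C13 quaternary, C16 the CH–O) and C17–C18 in the propanoate; Dec = (1S,2R,4aS,8aR)-4a-hydroxy-2,5,5,8a-tetramethyldecahydronaphthalen-1-yl.

**Step 1**
Reactants: 1 methyl (S)-3-hydroxy-2-methylpropanoate
Product: 2 methyl (S)-3-[(tert-butyldimethylsilyl)oxy]-2-methylpropanoate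
Conditions: TBSCl, imidazole, CH2Cl2, 0 °C to rt
Reagents that add atoms: tert-butyldimethylsilyl chloride, CC(C)(C)[Si](C)(C)Cl
Why: Standard silylation of the primary alcohol; the stereocentre is not involved.

**Step 2**
Reactants: 2 methyl (S)-3-[(tert-butyldimethylsilyl)oxy]-2-methylpropanoate
Product: 3 (S)-3-[(tert-butyldimethylsilyl)oxy]-2-methylpropanal
Conditions: i-Bu2AlH, CH2Cl2, −78 °C; aqueous potassium sodium tartrate
Reagents that add atoms: none
Why: Partial hydride reduction of the ester at low temperature stops at the aldehyde, which is used at once so that its α-stereocentre does not epimerise.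

**Step 3**
Reactants: 3 (S)-3-[(tert-butyldimethylsilyl)oxy]-2-methylpropanal
Product: 4 (R)-tert-butyldimethyl[(2-methylbut-3-en-1-yl)oxy]silane
Conditions: Ph3PCH3Br, KOt-Bu, THF, 0 °C
Reagents that add atoms: methyltriphenylphosphonium bromide, C[P+](c1ccccc1)(c1ccccc1)c1ccccc1.[Br-]
Why: Wittig methylenation installs the future ene-donor vinyl group (C6=C7) next to the C8 stereocentre, which keeps its configuration (descriptor changes by priority only).

**Step 4**
Reactants: 4 (R)-tert-butyldimethyl[(2-methylbut-3-en-1-yl)oxy]silane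
Product: 5 (R)-4-bromo-3-methylbut-1-ene
Conditions: Ph3PBr2, CH2Cl2, 0 °C to rt
Reagents that add atoms: dibromotriphenylphosphorane, BrP(Br)(c1ccccc1)(c1ccccc1)c1ccccc1
Why: Direct conversion of a primary silyl ether into the bromide by the bromophosphonium reagent (SN2 at the primary carbon) avoids isolating the volatile alcohol.

**Step 5**
Reactants: 5 (R)-4-bromo-3-methylbut-1-ene
Product: 6 [(R)-2-methylbut-3-en-1-yl]triphenylphosphonium bromide
Conditions: PPh3, MeCN, sealed tube, 85 °C
Reagents that add atoms: triphenylphosphine, c1ccc(cc1)P(c1ccccc1)c1ccccc1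
Why: SN2 quaternisation of the primary bromide gives a crystalline Wittig salt.

**Step 6**
Reactants: 6 [(R)-2-methylbut-3-en-1-yl]triphenylphosphonium bromide; 7 (R)-2,2-dimethyl-1,3-dioxolane-4-carbaldehyde
Product: 9 (4S)-2,2-dimethyl-4-[(1Z,3R)-3-methylpenta-1,4-dien-1-yl]-1,3-dioxolane, via phosphorus ylide 8 (not isolated)
Conditions: KN(SiMe3)2, THF, −78 °C; then 7, −78 °C to rt
Reagents that add atoms: none
Why: Salt-free Wittig reaction of a non-stabilised ylide with an α-alkoxy aldehyde gives the Z-alkene (C9=C11) under kinetic control; both existing stereocentres are carried through.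

**Step 7**
Reactants: 9 (4S)-2,2-dimethyl-4-[(1Z,3R)-3-methylpenta-1,4-dien-1-yl]-1,3-dioxolane
Product: 10 (2S,3Z,5R)-5-methylhepta-3,6-diene-1,2-diol
Conditions: AcOH/H2O (4:1), 40 °C
Reagents that add atoms: none
Why: Mild acid hydrolysis of the acetonide leaves the skipped diene and the allylic carbinol untouched.

**Step 8**
Reactants: 10 (2S,3Z,5R)-5-methylhepta-3,6-diene-1,2-diol
Product: 11 (2S,3Z,5R)-1-[(tert-butyldimethylsilyl)oxy]-5-methylhepta-3,6-dien-2-ol
Conditions: TBSCl, imidazole, CH2Cl2, −20 °C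
Reagents that add atoms: tert-butyldimethylsilyl chloride, CC(C)(C)[Si](C)(C)Cl
Why: Selective silylation of the primary hydroxyl leaves the secondary Z-allylic alcohol (C12–OH) free for the enol-ether exchange.

**Step 9**
Reactants: 12 2,2,6-trimethylcyclohexan-1-one
Product: 14 1-methoxy-2,6,6-trimethylcyclohex-1-ene, via dimethyl ketal 13 (not isolated)
Conditions: HC(OMe)3, p-TsOH·H2O (cat.), MeOH, 60 °C; then NH4H2PO4 (cat.), distillation, 150 °C
Reagents that add atoms: trimethyl orthoformate, COC(OC)OC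
Why: Acid-catalysed ketalisation and thermal loss of methanol give the only possible enol ether, because C4 carries no hydrogen.

**Step 10**
Reactants: 11 (2S,3Z,5R)-1-[(tert-butyldimethylsilyl)oxy]-5-methylhepta-3,6-dien-2-ol; 14 1-methoxy-2,6,6-trimethylcyclohex-1-ene
Product: 18 (1S,4aS,8aR)-1-[(E)-3-[(tert-butyldimethylsilyl)oxy]prop-1-en-1-yl]-2,5,5,8a-tetramethyl-1,5,6,7,8,8a-hexahydronaphthalen-4a(4H)-ol, via mixed ketal 15 (not isolated), via allyl enol ether 16 (not isolated), via Claisen ketone 17 (not isolated)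
Conditions: 14 (4 equiv), 2,6-dimethylphenol (0.3 equiv), toluene, sealed tube, 140 °C then 190 °C
Reagents that add atoms: none
Why: Proposed new method: acid-catalysed exchange of the enol ether with the allylic alcohol gives allyl enol ether 16, whose [3,3] shift forms C9–C10, and the C5 ketone so unmasked is then attacked by the terminal vinyl carbon C6 with suprafacial transfer of the allylic C8 hydrogen to oxygen (intramolecular carbonyl-ene), which forms C5–C6 and leaves the alkene at C7=C8. The closest known reaction types are one-pot Claisen/carbonyl-ene sequences of 2-alkylcycloalkenyl methyl ethers with Z-allylic alcohols and thermal ene cyclisations of unsaturated ketones; new here is the pairing of a ketone flanked by two quaternary carbons with a monosubstituted vinyl donor. The Claisen step runs through a chair in which the CH2OTBS group on C12 is equatorial and the Z-substituent axial, so the (S)-configuration of C12 is transferred to C9 (S) and C10 (R) and the new C11=C12 alkene is E. Ring B closes as a six-membered ring that takes in all three ene carbons (C6, C7, C8) through a boat-like array in which O5 and the C8 hydrogen bridge C5 and C8; since that hydrogen lies on the β face in (R)-C8, oxygen can only end β, cis to the C10 methyl, which sets C5 (S) while C8 becomes sp2. Selectivity needed is chair over boat in the shift (secured by the 1,3-diaxial clash an axial C12 substituent would have with the Z-substituent) and ene closure over Cope rearrangement of the 1,5-diene in 17 (favoured by the fully substituted C9–C10 tether that holds C6 against C5).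

**Step 11**
Reactants: 18 (1S,4aS,8aR)-1-[(E)-3-[(tert-butyldimethylsilyl)oxy]prop-1-en-1-yl]-2,5,5,8a-tetramethyl-1,5,6,7,8,8a-hexahydronaphthalen-4a(4H)-ol
Product: 19 (1S,2R,4aS,8aR)-1-{3-[(tert-butyldimethylsilyl)oxy]propyl}-2,5,5,8a-tetramethyloctahydronaphthalen-4a(2H)-ol
Conditions: H2 (1 atm), [Ir(cod)(PCy3)(py)]PF6 (5 mol%), CH2Cl2, rt
Reagents that add atoms: none
Why: Hydroxyl-directed homogeneous hydrogenation delivers H2 to C7=C8 from the face of the C5 hydroxyl, setting C8 (R) with its methyl trans to the C9 chain, and saturates C11=C12 in the same operation.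

**Step 12**
Reactants: 19 (1S,2R,4aS,8aR)-1-{3-[(tert-butyldimethylsilyl)oxy]propyl}-2,5,5,8a-tetramethyloctahydronaphthalen-4a(2H)-ol
Product: 20 (1S,2R,4aS,8aR)-1-(3-hydroxypropyl)-2,5,5,8a-tetramethyloctahydronaphthalen-4a(2H)-ol
Conditions: n-Bu4NF, THF, rt; aqueous NH4Cl
Reagents that add atoms: none
Why: Fluoride desilylation frees the primary C13 alcohol.

**Step 13**
Reactants: 20 (1S,2R,4aS,8aR)-1-(3-hydroxypropyl)-2,5,5,8a-tetramethyloctahydronaphthalen-4a(2H)-ol
Product: 21 3-(Dec)propanal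
Conditions: Dess–Martin periodinane, NaHCO3, CH2Cl2, 0 °C
Reagents that add atoms: none
Why: Dess–Martin oxidation converts only the primary alcohol; the hindered tertiary C5 alcohol cannot be oxidised.

**Step 14**
Reactants: 21 3-(Dec)propanal
Product: 22 (1S,2R,4aS,8aR)-1-(but-3-yn-1-yl)-2,5,5,8a-tetramethyloctahydronaphthalen-4a(2H)-ol
Conditions: dimethyl (1-diazo-2-oxopropyl)phosphonate, K2CO3, MeOH, rt
Reagents that add atoms: dimethyl (1-diazo-2-oxopropyl)phosphonate, CC(=O)C(=[N+]=[N-])P(=O)(OC)OC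
Why: Seyferth–Gilbert homologation with the Bestmann–Ohira reagent turns the C13 aldehyde into the terminal alkyne C13≡C14 under mild base.

**Step 15**
Reactants: 22 (1S,2R,4aS,8aR)-1-(but-3-yn-1-yl)-2,5,5,8a-tetramethyloctahydronaphthalen-4a(2H)-ol
Product: 24 (3E)-6-(Dec)-4-methylhex-3-en-1-ol, via alkenylalane 23 (not isolated)
Conditions: Me3Al (4 equiv), Cp2ZrCl2 (0.3 equiv), CH2Cl2, rt; then n-BuLi, THF, −78 °C; ethylene oxide, −78 to 0 °C
Reagents that add atoms: trimethylaluminium, C[Al](C)C; ethylene oxide, C1CO1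
Why: Negishi Zr-catalysed syn-methylalumination puts the methyl on C13 and aluminium on C14, and the derived alanate opens ethylene oxide with retention, giving the E-trisubstituted alkene.

**Step 16**
Reactants: 24 (3E)-6-(Dec)-4-methylhex-3-en-1-ol
Product: 25 (3E)-6-(Dec)-4-methylhex-3-enal
Conditions: Dess–Martin periodinane, NaHCO3, CH2Cl2, 0 °C
Reagents that add atoms: none
Why: Buffered Dess–Martin oxidation gives the β,γ-unsaturated aldehyde without conjugation of the alkene; it is used directly.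

**Step 17**
Reactants: 25 (3E)-6-(Dec)-4-methylhex-3-enal
Product: 26 methyl (2Z,5E)-8-(Dec)-2,6-dimethylocta-2,5-dienoate
Conditions: (CF3CH2O)2P(O)CH(CH3)CO2CH3, KN(SiMe3)2, 18-crown-6, THF, −78 °C
Reagents that add atoms: methyl 2-[bis(2,2,2-trifluoroethoxy)phosphoryl]propanoate, COC(=O)C(C)P(=O)(OCC(F)(F)F)OCC(F)(F)F
Why: Still–Gennari olefination gives the Z-α-methyl enoate, the geometry needed for the later lactone tether.

**Step 18**
Reactants: 26 methyl (2Z,5E)-8-(Dec)-2,6-dimethylocta-2,5-dienoate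
Product: 27 methyl (2Z)-4-{(2S,3S)-3-[2-(Dec)ethyl]-3-methyloxiran-2-yl}-2-methylbut-2-enoate
Conditions: L-fructose-derived Shi ketone (0.3 equiv), KHSO5, K2CO3, n-Bu4NHSO4, MeCN/CH2(OMe)2/aqueous Na2B4O7 buffer, 0 °C
Reagents that add atoms: potassium peroxymonosulfate, [K+].OOS(=O)(=O)[O-]
Why: Shi asymmetric epoxidation attacks only the electron-rich E-trisubstituted alkene and the chiral dioxirane sets C13 and C14 (both S) by reagent control; the enoate is inert.

**Step 19**
Reactants: 27 methyl (2Z)-4-{(2S,3S)-3-[2-(Dec)ethyl]-3-methyloxiran-2-yl}-2-methylbut-2-enoate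
Product: 29 (6S)-6-[(2R)-2-hydroperoxy-4-(Dec)butan-2-yl]-3-methyl-5,6-dihydro-2H-pyran-2-one, via hydroxy hydroperoxide 28 (not isolated)
Conditions: anhydrous H2O2 in Et2O (10 equiv), H3PMo12O40 (5 mol%), Et2O, 0 °C to rt
Reagents that add atoms: hydrogen peroxide, OO
Why: Heteropolyacid-catalysed perhydrolysis opens the epoxide at tertiary C13 with inversion (C13 becomes R, C14 keeps its oxygen and configuration), and the freed C14 hydroxyl then lactonises onto the cis-disposed Z-ester under the same acid.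

**Step 20**
Reactants: 29 (6S)-6-[(2R)-2-hydroperoxy-4-(Dec)butan-2-yl]-3-methyl-5,6-dihydro-2H-pyran-2-one
Product: 30 (1S,4R,5S,8S)-4-[2-(Dec)ethyl]-4,8-dimethyl-2,3,6-trioxabicyclo[3.3.1]nonan-7-one
Conditions: Et3N (0.5 equiv), CF3CH2OH, 0 °C to rt
Reagents that add atoms: none
Why: Intramolecular peroxy-Michael addition (6-exo-trig) closes the dioxane; the lactone tether lets the hydroperoxide reach C16 only on the face cis to C13 (C16 S), and the lactone enolate is protonated on its exo face so that the C17 methyl ends equatorial (C17 S, also the more stable epimer).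

**Step 21**
Reactants: 30 (1S,4R,5S,8S)-4-[2-(Dec)ethyl]-4,8-dimethyl-2,3,6-trioxabicyclo[3.3.1]nonan-7-one
Product: 31 methyl (2S)-2-{(3S,5S,6R)-6-[2-(Dec)ethyl]-5-hydroxy-6-methyl-1,2-dioxan-3-yl}propanoate
Conditions: K2CO3 (0.1 equiv), MeOH, 0 °C
Reagents that add atoms: methanol, CO
Why: Transesterification of the strained bridged lactone releases the methyl ester and the C14 hydroxyl without touching a stereocentre, the cold, weakly basic medium being chosen to avoid retro-Michael opening.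

**Step 22**
Reactants: 31 methyl (2S)-2-{(3S,5S,6R)-6-[2-(Dec)ethyl]-5-hydroxy-6-methyl-1,2-dioxan-3-yl}propanoate
Product: 32 methyl (2S)-2-{(3S,5S,6R)-6-[2-(Dec)ethyl]-6-methyl-5-[(phenoxycarbonothioyl)oxy]-1,2-dioxan-3-yl}propanoate
Conditions: PhOC(S)Cl, pyridine, DMAP (cat.), CH2Cl2, 0 °C to rt
Reagents that add atoms: O-phenyl chlorothionoformate, S=C(Cl)Oc1ccccc1
Why: Thionocarbonate formation should occur only at the secondary C14 hydroxyl, because the tertiary C5 hydroxyl is shielded by two quaternary carbons.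

**Step 23**
Reactants: 32 methyl (2S)-2-{(3S,5S,6R)-6-[2-(Dec)ethyl]-6-methyl-5-[(phenoxycarbonothioyl)oxy]-1,2-dioxan-3-yl}propanoate
Product: 33 methyl (2S)-2-{(3S,6R)-6-[2-(Dec)ethyl]-6-methyl-1,2-dioxan-3-yl}propanoate
Conditions: n-Bu3SnH (5 equiv, concentrated), Et3B, air, toluene, rt
Reagents that add atoms: none
Why: Barton–McCombie deoxygenation removes the temporary C14 oxygen, the C14 radical being trapped by tin hydride faster than it attacks the O–O bond (as in tin hydride reductions of β-halo cyclic peroxides), and no stereocentre is formed.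

**Compound list**
1 | methyl (S)-3-hydroxy-2-methylpropanoate | COC(=O)[C@@H](C)CO | starting material
2 | methyl (S)-3-[(tert-butyldimethylsilyl)oxy]-2-methylpropanoate | COC(=O)[C@@H](C)CO[Si](C)(C)C(C)(C)C | intermediate
3 | (S)-3-[(tert-butyldimethylsilyl)oxy]-2-methylpropanal | O=C[C@@H](C)CO[Si](C)(C)C(C)(C)C | intermediate
4 | (R)-tert-butyldimethyl[(2-methylbut-3-en-1-yl)oxy]silane | C=C[C@@H](C)CO[Si](C)(C)C(C)(C)C | intermediate
5 | (R)-4-bromo-3-methylbut-1-ene | C=C[C@@H](C)CBr | intermediate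
6 | [(R)-2-methylbut-3-en-1-yl]triphenylphosphonium bromide | C=C[C@@H](C)C[P+](c1ccccc1)(c1ccccc1)c1ccccc1.[Br-] | intermediate
7 | (R)-2,2-dimethyl-1,3-dioxolane-4-carbaldehyde | O=C[C@H]1COC(C)(C)O1 | starting material
8 | [(R)-2-methylbut-3-en-1-ylidene]triphenylphosphorane | C=C[C@@H](C)C=P(c1ccccc1)(c1ccccc1)c1ccccc1 | intermediate (not isolated)
9 | (4S)-2,2-dimethyl-4-[(1Z,3R)-3-methylpenta-1,4-dien-1-yl]-1,3-dioxolane | C=C[C@@H](C)/C=C\[C@H]1COC(C)(C)O1 | intermediate
10 | (2S,3Z,5R)-5-methylhepta-3,6-diene-1,2-diol | C=C[C@@H](C)/C=C\[C@H](O)CO | intermediate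
11 | (2S,3Z,5R)-1-[(tert-butyldimethylsilyl)oxy]-5-methylhepta-3,6-dien-2-ol | C=C[C@@H](C)/C=C\[C@H](O)CO[Si](C)(C)C(C)(C)C | intermediate
12 | 2,2,6-trimethylcyclohexan-1-one (racemic) | CC1CCCC(C)(C)C1=O | starting material
13 | 1,1-dimethoxy-2,2,6-trimethylcyclohexane | COC1(OC)C(C)CCCC1(C)C | intermediate (not isolated)
14 | 1-methoxy-2,6,6-trimethylcyclohex-1-ene | COC1=C(C)CCCC1(C)C | intermediate
15 | mixed methyl allyl ketal of 12 with alcohol 11 (mixture at the two ring stereocentres) | COC1(O[C@H](CO[Si](C)(C)C(C)(C)C)/C=C\[C@H](C)C=C)C(C)CCCC1(C)C | intermediate (not isolated)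
16 | tert-butyldimethyl{[(2S,3Z,5R)-5-methyl-2-[(2,6,6-trimethylcyclohex-1-en-1-yl)oxy]hepta-3,6-dien-1-yl]oxy}silane | CC1=C(O[C@H](CO[Si](C)(C)C(C)(C)C)/C=C\[C@H](C)C=C)C(C)(C)CCC1 | intermediate (not isolated)
17 | (2R)-2-[(3R,4S,5E)-7-[(tert-butyldimethylsilyl)oxy]-3-methylhepta-1,5-dien-4-yl]-2,6,6-trimethylcyclohexan-1-one | CC(C)(C)[Si](C)(C)OC/C=C/[C@H]([C@@]1(C)CCCC(C)(C)C1=O)[C@H](C)C=C | intermediate (not isolated)
18 | (1S,4aS,8aR)-1-[(E)-3-[(tert-butyldimethylsilyl)oxy]prop-1-en-1-yl]-2,5,5,8a-tetramethyl-1,5,6,7,8,8a-hexahydronaphthalen-4a(4H)-ol | CC(C)(C)[Si](C)(C)OC/C=C/[C@H]1C(C)=CC[C@]2(O)C(C)(C)CCC[C@]12C | intermediate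
19 | (1S,2R,4aS,8aR)-1-{3-[(tert-butyldimethylsilyl)oxy]propyl}-2,5,5,8a-tetramethyloctahydronaphthalen-4a(2H)-ol | CC(C)(C)[Si](C)(C)OCCC[C@H]1[C@H](C)CC[C@]2(O)C(C)(C)CCC[C@]12C | intermediate
20 | (1S,2R,4aS,8aR)-1-(3-hydroxypropyl)-2,5,5,8a-tetramethyloctahydronaphthalen-4a(2H)-ol | OCCC[C@H]1[C@H](C)CC[C@]2(O)C(C)(C)CCC[C@]12C | intermediate
21 | 3-(Dec)propanal | O=CCC[C@H]1[C@H](C)CC[C@]2(O)C(C)(C)CCC[C@]12C | intermediate
22 | (1S,2R,4aS,8aR)-1-(but-3-yn-1-yl)-2,5,5,8a-tetramethyloctahydronaphthalen-4a(2H)-ol | C#CCC[C@H]1[C@H](C)CC[C@]2(O)C(C)(C)CCC[C@]12C | intermediate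
23 | (E)-alkenyl(dimethyl)alane from 22, tertiary hydroxyl as its dimethylaluminium alkoxide | C[Al](C)/C=C(\C)CC[C@H]1[C@H](C)CC[C@]2(O[Al](C)C)C(C)(C)CCC[C@]12C | intermediate (not isolated)
24 | (3E)-6-(Dec)-4-methylhex-3-en-1-ol | OCC/C=C(\C)CC[C@H]1[C@H](C)CC[C@]2(O)C(C)(C)CCC[C@]12C | intermediate
25 | (3E)-6-(Dec)-4-methylhex-3-enal | O=CC/C=C(\C)CC[C@H]1[C@H](C)CC[C@]2(O)C(C)(C)CCC[C@]12C | intermediate
26 | methyl (2Z,5E)-8-(Dec)-2,6-dimethylocta-2,5-dienoate | COC(=O)/C(C)=C\C/C=C(\C)CC[C@H]1[C@H](C)CC[C@]2(O)C(C)(C)CCC[C@]12C | intermediate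
27 | methyl (2Z)-4-{(2S,3S)-3-[2-(Dec)ethyl]-3-methyloxiran-2-yl}-2-methylbut-2-enoate | COC(=O)/C(C)=C\C[C@@H]1O[C@@]1(C)CC[C@H]2[C@H](C)CC[C@]3(O)C(C)(C)CCC[C@]23C | intermediate
28 | methyl (2Z,5S,6R)-8-(Dec)-6-hydroperoxy-5-hydroxy-2,6-dimethyloct-2-enoate | COC(=O)/C(C)=C\C[C@H](O)[C@](C)(OO)CC[C@H]1[C@H](C)CC[C@]2(O)C(C)(C)CCC[C@]12C | intermediate (not isolated)
29 | (6S)-6-[(2R)-2-hydroperoxy-4-(Dec)butan-2-yl]-3-methyl-5,6-dihydro-2H-pyran-2-one | CC1=CC[C@H](OC1=O)[C@](C)(OO)CC[C@H]2[C@H](C)CC[C@]3(O)C(C)(C)CCC[C@]23C | intermediate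
30 | (1S,4R,5S,8S)-4-[2-(Dec)ethyl]-4,8-dimethyl-2,3,6-trioxabicyclo[3.3.1]nonan-7-one | C[C@@H]1C(=O)O[C@H]2C[C@@H]1OO[C@]2(C)CC[C@H]3[C@H](C)CC[C@]4(O)C(C)(C)CCC[C@]34C | intermediate
31 | methyl (2S)-2-{(3S,5S,6R)-6-[2-(Dec)ethyl]-5-hydroxy-6-methyl-1,2-dioxan-3-yl}propanoate | COC(=O)[C@@H](C)[C@@H]1C[C@H](O)[C@@](C)(CC[C@H]2[C@H](C)CC[C@]3(O)C(C)(C)CCC[C@]23C)OO1 | intermediate
32 | methyl (2S)-2-{(3S,5S,6R)-6-[2-(Dec)ethyl]-6-methyl-5-[(phenoxycarbonothioyl)oxy]-1,2-dioxan-3-yl}propanoate | COC(=O)[C@@H](C)[C@@H]1C[C@H](OC(=S)Oc2ccccc2)[C@@](C)(CC[C@H]3[C@H](C)CC[C@]4(O)C(C)(C)CCC[C@]34C)OO1 | intermediate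
33 | methyl (2S)-2-[(3S,6R)-6-{2-[(1S,2R,4aS,8aR)-4a-hydroxy-2,5,5,8a-tetramethyldecahydronaphthalen-1-yl]ethyl}-6-methyl-1,2-dioxan-3-yl]propanoate | COC(=O)[C@@H](C)[C@@H]1CC[C@@](C)(CC[C@H]2[C@H](C)CC[C@]3(O)C(C)(C)CCC[C@]23C)OO1 | target

**Totals**
Total step count: 23. Longest linear sequence: 22 steps (steps 1–8 and 10–23).

**Steps most likely to fail**

Step 10 (Proposed new method). The ene stage may not close ring B before ketone 17 is consumed by Cope rearrangement of its 1,5-diene or by thermal decomposition, because a monosubstituted vinyl group is a weak ene donor towards a very hindered ketone.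

Step 19. The tertiary C13–O bond may ionise ahead of peroxide attack, which would erode the configuration at C13, or the epoxide may rearrange to a ketone by hydride shift. Fallback: setting out from 26, Co(acac)2-catalysed hydroperoxysilylation (O2, Et3SiH, ClCH2CH2Cl) of the trisubstituted alkene gives the tertiary triethylsilyl peroxide F1 as both C13 epimers. HF·pyridine frees the hydroperoxide F2, and Et2NH in CF3CH2OH cyclises it onto the enoate by peroxy-Michael addition. The diastereomers are separated by HPLC, and the one carrying the configuration of the route re-enters at 33.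

Step 23. The C14 radical may attack the neighbouring O–O bond (epoxide formation with ring opening), or stannyl radicals may reduce the peroxide. Fallback: setting out from 31, Martin sulfurane Ph2S[OC(CF3)2Ph]2 in CH2Cl2 dehydrates the C14 hydroxyl towards C15, the only side carrying β-hydrogens, to give the 3,6-dihydro-1,2-dioxine F3. Diimide from KO2CN=NCO2K and AcOH then saturates C14=C15 without touching the peroxide and returns to 33.

**Further compounds**
F1 | step 19 | methyl (2Z)-8-(Dec)-2,6-dimethyl-6-[(triethylsilyl)peroxy]oct-2-enoate (both C13 epimers) | COC(=O)/C(C)=C\CCC(C)(OO[Si](CC)(CC)CC)CC[C@H]1[C@H](C)CC[C@]2(O)C(C)(C)CCC[C@]12C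
F2 | step 19 | methyl (2Z)-8-(Dec)-6-hydroperoxy-2,6-dimethyloct-2-enoate (both C13 epimers) | COC(=O)/C(C)=C\CCC(C)(OO)CC[C@H]1[C@H](C)CC[C@]2(O)C(C)(C)CCC[C@]12C
F3 | step 23 | methyl (2S)-2-{(3S,6R)-6-[2-(Dec)ethyl]-6-methyl-3,6-dihydro-1,2-dioxin-3-yl}propanoate | COC(=O)[C@@H](C)[C@@H]1C=C[C@@](C)(CC[C@H]2[C@H](C)CC[C@]3(O)C(C)(C)CCC[C@]23C)OO1
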